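The readings are calculated on assumed constants, noise included.

How much target does the flask hold at 50 min, with less free catalyst than the ochre and amber runs and a later time than their last reading?

* amount of target at 50 min, in percent of the solid substrate charged
* concentration of starting material in solution at 50 min, in percent of saturation

| flask | solid substrate | partner | free catalyst | second catalyst | remark | time |
|---|---|---|---|---|---|---|
| ochre | 0.070 M | 0.091 M | 1.2 mM | 14 mM | run made earlier |  |
| amber | 0.070 M | 0.091 M | 1.8 mM | 14 mM | run made earlier |  |
| green | 0.035 M | 0.091 M | 0.84 mM | 14 mM | run made earlier |  |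
| flask | 0.070 M | 0.0910 M | 0.84 mM | 14 mM |  | 50 min |

| run | time / min | target / % | starting material / % | solid substrate / % |
|---|---|---|---|---|
| ochre | 6.00 | 1 | 16 | 81 |
| ochre | 12.0 | 6 | 28 | 68 |
| ochre | 20.0 | 7 | 34 | 50 |
| ochre | 25.0 | 11 | 41 | 41 |
| ochre | 30.0 | 16 | 43 | 37 |
| ochre | 40.0 | 26 | 48 | 23 |
| amber | 6.00 | 4 | 14 | 81 |
| amber | 12.0 | 3 | 27 | 69 |
| amber | 20.0 | 10 | 34 | 50 |
| amber | 25.0 | 14 | 38 | 42 |
| amber | 30.0 | 20 | 39 | 32 |
| amber | 40.0 | 37 | 42 | 13 |
| green | 3.00 | 0 | 20 | 83 |
| green | 6.00 | 2 | 34 | 63 |
| green | 12.0 | 2 | 57 | 37 |
| green | 20.0 | 12 | 75 | 6 |
| green | 40.0 | 34 | 57 | 1 |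

(scatter of a reading: 2 percentage points)

- as a solid, counted per litre of solution: solid substrate
- at the start none of the solid substrate is in solution
- starting material means what is dissolved; the solid is not counted in it
- starting material is what solid substrate becomes in solution

We work in logarithms. First, what does free catalyst buy? At 40.0 min, the ochre and amber runs differ in free catalyst, 1.2 mM against 1.8 mM, and target reads 26% against 37%. The slope of log target against log free catalyst, at fixed time and other charges, is 0.870; we call it the apparent order in free catalyst, a reading that carries the scatter of 2 percentage points. If that order holds down to our flask's smaller charge, the charge multiplies the ochre target, at fixed time, by 0.733.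

Then, what does the extra time buy? From 25.0 min to 40.0 min, ochre target rises from 11% to 26%, a log-log slope of 1.83. If that slope lasts to 50 min, the factor is 1.50. Our own estimate is 28.7%.

The forecast gives 31% target and starting material at 73% of saturation, with its saturation concentration “Csat ≈ 0.05 M, though this is poorly fixed”.

The flask gives 28.1% target and starting material at 65.4% of saturation: the forecast's target is within tolerance, and its saturation figure is 7.6 points too high.

    starting material + free catalyst → free catalyst + intermediate (k = 19.8 M⁻¹ min⁻¹)
    2 starting material → self-condensation product (k = 6.19 × 10⁻⁴ M⁻¹ min⁻¹)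
    partner + second catalyst + intermediate → second catalyst + target (k = 180 M⁻² min⁻¹)
    solid substrate ⇌ starting material, rate k4*(cs4 - [starting material]) while solid is left; crystals form when [starting material] > cs4 (solubility = 0.0600 M, k = 0.0386 min⁻¹)

At 50.0 min, starting material in this flask is still made 1.22 times faster than it is used, and it stands at 56.1% beside 28.1% target. Its half-life toward intermediate, by that step alone with the other concentrations as charged, is 42 min, shorter than the run. Applied to the 37.0% that the ochre charge reaches at 50 min, the apparent order gives 27.1% for this flask, against 28.1%. For the neighbour flask with 0.0014 M free catalyst, other charges and time as in this flask, the apparent order multiplies 28.1% by a factor of 1.56, which gives 43.8%; the computed result is 41.3%.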